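**Plan**

1. Numbering used below: C1 = ring CH bearing the isopropenyl group; C2 = CH2 between C1 and the furan; furan carbons C3 (bonded to C2), C4 (CO2Me), C5 (H), C6; then C7, C8 (Me, OH), C9, C10 (ketone), C11 (OH), C12 (CO2Me), C13, C14 back to C1.
2. The last retrosynthetic cut opens the furan and the 14-membered carbocycle together, at C4–C5 and at O–C3. The 2,5-dialkylfuran-3-carboxylate (O, C3–C6) is the dehydrated form of a C3/C6 1,4-diketone; C4 is the acidic carbon of a β-keto ester and C5 the α-carbon of the C6 ketone, two donor carbons, so C5 is polarity-reversed as a bromomethyl ketone that already carries the future ring oxygen on C6.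
3. Further cuts: C3–C4 (Roskamp homologation), C9–C10 (nickel-catalysed acid/iodide ketone synthesis), C12–C13 (malate dianion alkylation), C6–C7 (alkynylation of an epoxide).
4. Forward: (S)-carvone is cut twice in its ring to give the C13–C14–C1–C2–C3 arm; this is joined to (R)-malate (C10–C12), then to the C5–C9 piece from (S)-2-methylglycidol; both chain ends are unmasked, and carbocycle and furan close in one flask; desilylation ends the route.
5. Stereochemistry: C1 from carvone (kept through the ring cleavage), C11 from (R)-malate, C12 by anti alkylation under control of C11, C8 from 2-methylglycidol; the key step creates no stereocenter.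

Key step: step 18

Assumption: (S)-2-methylglycidol is taken as purchasable; it is the product of the Ti(OiPr)4/tartrate-catalysed asymmetric epoxidation of 2-methylprop-2-en-1-ol.

**Route**

Step 1
Reactants: 1 (S)-(+)-carvone
Product: 2 (1S,4S,6S)-1-methyl-4-(prop-1-en-2-yl)-7-oxabicyclo[4.1.0]heptan-2-one
Conditions: H2O2 (30 % aq.), NaOH (cat.), MeOH, 0 °C
Reagents that add atoms: hydrogen peroxide (OO)
Why: Weitz–Scheffer nucleophilic epoxidation, in which hydroperoxide adds only to the electron-poor enone double bond and leaves the isopropenyl group alone; the epoxide should form trans to the isopropenyl group, and both new stereocenters are removed in step 2.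

Step 2
Reactants: 2 carvone epoxide
Product: 4 (3S)-5-oxo-3-(prop-1-en-2-yl)pentanoic acid, via dihydroxy ketone 3 (not isolated)
Conditions: H5IO6 (2.5 equiv), THF/H2O, 0 → 25 °C
Reagents that add atoms: water (O)
Why: Periodic acid opens the epoxide to the keto diol and then performs glycol-type cleavage of both the diol and the resulting 1,2-dicarbonyl unit, which excises the methyl-bearing ring carbon as acetic acid and leaves the two arms of the untouched stereocenter differentiated as acid and aldehyde.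

Step 3
Reactants: 4 (3S)-5-oxo-3-(prop-1-en-2-yl)pentanoic acid
Product: 5 (3S)-5,5-dimethoxy-3-(prop-1-en-2-yl)pentanoic acid
Conditions: HC(OMe)3, MeOH, pyridinium p-toluenesulfonate (cat.), 25 °C
Reagents that add atoms: trimethyl orthoformate (COC(OC)OC); methanol (CO)
Why: Acid-catalysed acetalisation with the orthoformate as water scavenger should protect the aldehyde selectively, because the carboxylic acid esterifies far more slowly under this weak acid.

Step 4
Reactants: 5 (3S)-5,5-dimethoxy-3-(prop-1-en-2-yl)pentanoic acid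
Product: 6 (3R)-5,5-dimethoxy-3-(prop-1-en-2-yl)pentan-1-ol
Conditions: LiAlH4, THF, 0 → 40 °C; aqueous NaOH work-up
Reagents that add atoms: none
Why: Hydride reduction of the carboxylic acid to the primary alcohol, with acetal and alkene inert to LiAlH4 (the descriptor changes only through the priority rules).

Step 5
Reactants: 6 (3R)-5,5-dimethoxy-3-(prop-1-en-2-yl)pentan-1-ol
Product: 7 (3S)-5-iodo-1,1-dimethoxy-3-(prop-1-en-2-yl)pentane
Conditions: I2, PPh3, imidazole, CH2Cl2, 0 °C
Reagents that add atoms: iodine (II)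
Why: Appel-type iodination (Garegg–Samuelsson conditions) of the primary alcohol by SN2 displacement of the alkoxyphosphonium ion, with imidazole buffering the acetal.

Step 6
Reactants: 7 (3S)-5-iodo-1,1-dimethoxy-3-(prop-1-en-2-yl)pentane; 8 dimethyl (R)-malate
Product: 9 dimethyl (2R,3S)-2-hydroxy-3-[(3R)-5,5-dimethoxy-3-(prop-1-en-2-yl)pentyl]butanedioate
Conditions: 8 (2.5 equiv), LiN(iPr)2 (5.2 equiv), THF, −78 → −20 °C; then 7, DMPU, −78 → 0 °C
Reagents that add atoms: none
Why: Fráter–Seebach alkylation, in which the chelated lithium alkoxide–enolate dianion of the malate is alkylated by the primary iodide on the face anti to the C11 alkoxide, so that C12 (S) is set by the malate center C11 (R).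

Step 7
Reactants: 9 dimethyl (2R,3S)-2-hydroxy-3-alkylbutanedioate
Product: 10 (2R,3S,6R)-2-hydroxy-8,8-dimethoxy-3-(methoxycarbonyl)-6-(prop-1-en-2-yl)octanoic acid
Conditions: LiOH (1.05 equiv), THF/H2O, 0 °C; 1 M HCl to pH 3
Reagents that add atoms: lithium hydroxide ([Li+].[OH-])
Why: Saponification should take place at the ester next to the free hydroxyl (C10), which is activated inductively and by the neighbouring hydroxyl, faster than at the C20 ester on the newly alkylated carbon, so one equivalent of hydroxide at 0 °C should stop at the mono-acid.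

Step 8
Reactants: 10 (2R,3S,6R)-2-hydroxy acid
Product: 12 (2R,3S,6R)-2-[(tert-butyldimethylsilyl)oxy]-8,8-dimethoxy-3-(methoxycarbonyl)-6-(prop-1-en-2-yl)octanoic acid, via silyl ester 11 (not isolated)
Conditions: TBSCl (2.5 equiv), imidazole, DMF, 25 °C; then K2CO3 (cat.), MeOH/H2O, 0 °C
Reagents that add atoms: tert-butyldimethylsilyl chloride (CC(C)(C)[Si](C)(C)Cl)
Why: Standard protection of a hydroxy acid by silylation of both oxygens followed by selective solvolysis of the labile silyl ester.

Step 9
Reactants: 13 (S)-2-methylglycidol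
Product: 14 [(2R)-2-methyloxiran-2-yl]methyl 4-methylbenzenesulfonate
Conditions: TsCl, Et3N, 4-(dimethylamino)pyridine (cat.), CH2Cl2, 0 °C
Reagents that add atoms: 4-methylbenzenesulfonyl chloride (Cc1ccc(cc1)S(=O)(=O)Cl)
Why: Sulfonylation of the primary alcohol, which does not involve the quaternary stereocenter (the descriptor changes only through the priority rules).

Step 10
Reactants: 14 [(2R)-2-methyloxiran-2-yl]methyl 4-methylbenzenesulfonate
Product: 16 trimethyl{3-[(2R)-2-methyloxiran-2-yl]prop-1-yn-1-yl}silane, via hydroxy tosylate 15 (not isolated)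
Conditions: Me3SiC≡CH, n-BuLi, THF, −78 °C; BF3·OEt2, then 14, −78 °C; aqueous work-up; then NaH, THF, 0 °C
Reagents that add atoms: (trimethylsilyl)acetylene (C#C[Si](C)(C)C)
Why: Yamaguchi-type Lewis-acid-assisted alkynylation of the epoxide at its unsubstituted carbon (C7) followed by Williamson closure of the tertiary alkoxide onto the tosylate, so that no bond to C8 is broken and its configuration is retained while the epoxide moves to the C9 arm.

Step 11
Reactants: 16 trimethyl{3-[(2R)-2-methyloxiran-2-yl]prop-1-yn-1-yl}silane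
Product: 17 (2R)-1-iodo-2-methyl-5-(trimethylsilyl)pent-4-yn-2-ol
Conditions: LiI, AcOH, THF, 0 → 25 °C
Reagents that add atoms: lithium iodide ([Li+].[I-])
Why: Buffered SN2 opening of the 2,2-disubstituted epoxide by iodide at the CH2 carbon (C9) gives the iodohydrin with C8 untouched.

Step 12
Reactants: 17 (2R)-1-iodo-2-methyl-5-(trimethylsilyl)pent-4-yn-2-ol
Product: 18 triethyl{[(2R)-1-iodo-2-methyl-5-(trimethylsilyl)pent-4-yn-2-yl]oxy}silane
Conditions: Et3SiOTf, 2,6-lutidine, CH2Cl2, −78 → 0 °C
Reagents that add atoms: triethylsilyl trifluoromethanesulfonate (CC[Si](CC)(CC)OS(=O)(=O)C(F)(F)F)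
Why: Silylation of the tertiary alcohol with the reactive silyl triflate, with a base too weak to close the iodohydrin back to the epoxide.

Step 13
Reactants: 12 (2R,3S,6R)-2-[(tert-butyldimethylsilyl)oxy] acid; 18 triethylsilyl-protected iodide
Product: 20 methyl (2S,3R,6R)-3-[(tert-butyldimethylsilyl)oxy]-2-[(3R)-5,5-dimethoxy-3-(prop-1-en-2-yl)pentyl]-6-methyl-4-oxo-6-[(triethylsilyl)oxy]-9-(trimethylsilyl)non-8-ynoate, via mixed carbonic anhydride 19 (not isolated)
Conditions: Boc2O, MgCl2, NiCl2·MeOCH2CH2OMe (10 mol %), 4,4′-di-tert-butyl-2,2′-bipyridine (12 mol %), Zn dust, N,N-dimethylacetamide, 25 °C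
Reagents that add atoms: none
Why: Nickel-catalysed reductive cross-electrophile ketone synthesis, in which the acid is activated in situ as the mixed anhydride, forms an acyl–nickel species and captures the primary alkyl radical from the iodide, joining C9 to C10 without touching esters, acetal, alkyne, alkene or any stereocenter.

Step 14
Reactants: 20 alkynylsilane ketone
Product: 21 methyl (2S,3R,6R)-9-bromo-3-[(tert-butyldimethylsilyl)oxy]-2-[(3R)-5,5-dimethoxy-3-(prop-1-en-2-yl)pentyl]-6-methyl-4-oxo-6-[(triethylsilyl)oxy]non-8-ynoate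
Conditions: N-bromosuccinimide, AgNO3 (20 mol %), acetone, 25 °C, dark
Reagents that add atoms: N-bromosuccinimide (O=C1CCC(=O)N1Br)
Why: Silver-catalysed bromodesilylation of the alkynylsilane through the silver acetylide, which is selective for the alkyne terminus over the 1,1-disubstituted alkene and must precede the introduction of the brominatable β-keto ester.

Step 15
Reactants: 21 bromoalkyne acetal
Product: 22 methyl (2S,3R,6R)-9-bromo-3-[(tert-butyldimethylsilyl)oxy]-6-methyl-4-oxo-2-[(3R)-5-oxo-3-(prop-1-en-2-yl)pentyl]-6-[(triethylsilyl)oxy]non-8-ynoate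
Conditions: pyridinium p-toluenesulfonate (cat.), acetone/H2O 10:1, 40 °C
Reagents that add atoms: water (O)
Why: Mild acid-catalysed hydrolysis (transacetalisation) of the dimethyl acetal under conditions that should spare the secondary tert-butyldimethylsilyl ether and the tertiary triethylsilyl ether.

Step 16
Reactants: 22 bromoalkyne aldehyde
Product: 23 methyl (2S,3R,6R)-9-bromo-3-[(tert-butyldimethylsilyl)oxy]-2-[(3R)-7-methoxy-5,7-dioxo-3-(prop-1-en-2-yl)heptyl]-6-methyl-4-oxo-6-[(triethylsilyl)oxy]non-8-ynoate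
Conditions: N2CHCO2Me, SnCl2 (15 mol %), CH2Cl2, 25 °C
Reagents that add atoms: methyl diazoacetate (COC(=O)C=[N+]=[N-])
Why: Roskamp reaction, in which SnCl2-catalysed addition of the diazo ester to the aldehyde, 1,2-hydride shift and loss of nitrogen give the β-keto ester (C3/C4) while the C10 ketone does not react.

Step 17
Reactants: 23 bromoalkyne β-keto ester
Product: 24 methyl (2S,3R,6S)-9-bromo-3-[(tert-butyldimethylsilyl)oxy]-2-[(3R)-7-methoxy-5,7-dioxo-3-(prop-1-en-2-yl)heptyl]-6-methyl-4,8-dioxo-6-[(triethylsilyl)oxy]nonanoate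
Conditions: Ph3PAuNTf2 (3 mol %), H2O (5 equiv), 1,4-dioxane, 25 °C
Reagents that add atoms: water (O)
Why: Gold-catalysed Markovnikov hydration of the 1-bromoalkyne places the carbonyl oxygen on C6 and gives the bromomethyl ketone under neutral conditions (the C8 descriptor changes only through the priority rules).

Step 18
Reactants: 24 bromomethyl ketone β-keto ester
Product: 26 dimethyl (3R,6R,7S,10R)-6-[(tert-butyldimethylsilyl)oxy]-3-methyl-5-oxo-10-(prop-1-en-2-yl)-3-[(triethylsilyl)oxy]-15-oxabicyclo[10.2.1]pentadeca-1(14),12-diene-7,13-dicarboxylate, via macrocyclic triketone 25 (not isolated)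
Conditions: Cs2CO3 (1.05 equiv), MeCN, 40 °C, 24 added by syringe pump to a final 1 mM; then TsOH·H2O (1.5 equiv), 4 Å molecular sieves, 40 °C
Reagents that add atoms: none
Why: Cs2CO3 removes a proton only from C4 (the β-keto ester CH2 is by far the most acidic site of 24), and the cesium enolate displaces bromide from C5 in an intramolecular SN2 reaction that forms C4–C5 and gives the 14-membered triketone 25; the acid then lets the C6 carbonyl oxygen, through its enol, add to the protonated C3 carbonyl, and loss of water forms O–C3 and aromatises the ring to the furan. The closest known reaction type is C-alkylation of a β-keto ester by an α-halo ketone followed by Paal–Knorr cyclodehydration of the 2-acyl-4-oxo ester, combined with high-dilution macrocyclic alkylation of β-keto ester enolates. The carbocycle closes in the 14-exo-tet mode (enolate alkylation) and the furan by 5-exo-trig addition of oxygen to C3 followed by dehydration. No stereocenter of 26 is made here: C4 of 25 arises as both epimers and is erased on aromatisation, while C1, C8, C11 and C12 are not touched, because the C–H bonds at C11 and C12 are far less acidic than C4–H and the base is consumed by the β-keto ester. The step needs ring closure over oligomerisation (slow addition to 1 mM), C- over O-alkylation, and substitution at C5 over aldol attack on C6, which would lead to the isomeric Feist–Benary furan (soft primary bromide, non-nucleophilic carbonate); it also needs the C8 and C11 oxygens kept out of the reaction, which the two silyl ethers secure, since a free C8 hydroxyl would close a five-membered ether onto C5.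

Step 19
Reactants: 26 bis-silyl ether of the target
Product: 27 dimethyl (3R,6R,7S,10R)-3,6-dihydroxy-3-methyl-5-oxo-10-(prop-1-en-2-yl)-15-oxabicyclo[10.2.1]pentadeca-1(14),12-diene-7,13-dicarboxylate (CNP0218204.1)
Conditions: HF·pyridine, pyridine, THF, 0 → 25 °C
Reagents that add atoms: none
Why: Fluoride-mediated cleavage of both silyl ethers under buffered, non-basic conditions that should avoid retro-aldol cleavage of the β-hydroxy ketone and epimerisation at C11.

**Compound list**

1 | (S)-(+)-carvone | CC1=CC[C@@H](CC1=O)C(C)=C | starting material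
2 | (1S,4S,6S)-1-methyl-4-(prop-1-en-2-yl)-7-oxabicyclo[4.1.0]heptan-2-one | C[C@]12O[C@H]1C[C@@H](CC2=O)C(C)=C | intermediate
3 | (2S,3R,5S)-2,3-dihydroxy-2-methyl-5-(prop-1-en-2-yl)cyclohexan-1-one | C[C@]1(O)[C@H](O)C[C@@H](CC1=O)C(C)=C | intermediate
4 | (3S)-5-oxo-3-(prop-1-en-2-yl)pentanoic acid | C=C(C)[C@@H](CC=O)CC(=O)O | intermediate
5 | (3S)-5,5-dimethoxy-3-(prop-1-en-2-yl)pentanoic acid | C=C(C)[C@@H](CC(OC)OC)CC(=O)O | intermediate
6 | (3R)-5,5-dimethoxy-3-(prop-1-en-2-yl)pentan-1-ol | C=C(C)[C@@H](CC(OC)OC)CCO | intermediate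
7 | (3S)-5-iodo-1,1-dimethoxy-3-(prop-1-en-2-yl)pentane | C=C(C)[C@@H](CC(OC)OC)CCI | intermediate
8 | dimethyl (R)-malate | COC(=O)C[C@@H](O)C(=O)OC | starting material
9 | dimethyl (2R,3S)-2-hydroxy-3-[(3R)-5,5-dimethoxy-3-(prop-1-en-2-yl)pentyl]butanedioate | C=C(C)[C@@H](CC(OC)OC)CC[C@H](C(=O)OC)[C@@H](O)C(=O)OC | intermediate
10 | (2R,3S,6R)-2-hydroxy-8,8-dimethoxy-3-(methoxycarbonyl)-6-(prop-1-en-2-yl)octanoic acid | C=C(C)[C@@H](CC(OC)OC)CC[C@H](C(=O)OC)[C@@H](O)C(=O)O | intermediate
11 | tert-butyldimethylsilyl ester of 12 | C=C(C)[C@@H](CC(OC)OC)CC[C@H](C(=O)OC)[C@@H](O[Si](C)(C)C(C)(C)C)C(=O)O[Si](C)(C)C(C)(C)C | intermediate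
12 | (2R,3S,6R)-2-[(tert-butyldimethylsilyl)oxy]-8,8-dimethoxy-3-(methoxycarbonyl)-6-(prop-1-en-2-yl)octanoic acid | C=C(C)[C@@H](CC(OC)OC)CC[C@H](C(=O)OC)[C@@H](O[Si](C)(C)C(C)(C)C)C(=O)O | intermediate
13 | (S)-2-methylglycidol, [(2S)-2-methyloxiran-2-yl]methanol | OC[C@]1(C)OC1 | starting material
14 | [(2R)-2-methyloxiran-2-yl]methyl 4-methylbenzenesulfonate | Cc1ccc(cc1)S(=O)(=O)OC[C@]1(C)OC1 | intermediate
15 | (2R)-2-hydroxy-2-methyl-5-(trimethylsilyl)pent-4-yn-1-yl 4-methylbenzenesulfonate | Cc1ccc(cc1)S(=O)(=O)OC[C@](C)(O)CC#C[Si](C)(C)C | intermediate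
16 | trimethyl{3-[(2R)-2-methyloxiran-2-yl]prop-1-yn-1-yl}silane | C1O[C@]1(C)CC#C[Si](C)(C)C | intermediate
17 | (2R)-1-iodo-2-methyl-5-(trimethylsilyl)pent-4-yn-2-ol | IC[C@](C)(O)CC#C[Si](C)(C)C | intermediate
18 | triethyl{[(2R)-1-iodo-2-methyl-5-(trimethylsilyl)pent-4-yn-2-yl]oxy}silane | IC[C@](C)(O[Si](CC)(CC)CC)CC#C[Si](C)(C)C | intermediate
19 | mixed anhydride of 12 with tert-butyl hydrogen carbonate | C=C(C)[C@@H](CC(OC)OC)CC[C@H](C(=O)OC)[C@@H](O[Si](C)(C)C(C)(C)C)C(=O)OC(=O)OC(C)(C)C | intermediate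
20 | methyl (2S,3R,6R)-3-[(tert-butyldimethylsilyl)oxy]-2-[(3R)-5,5-dimethoxy-3-(prop-1-en-2-yl)pentyl]-6-methyl-4-oxo-6-[(triethylsilyl)oxy]-9-(trimethylsilyl)non-8-ynoate | C=C(C)[C@@H](CC(OC)OC)CC[C@H](C(=O)OC)[C@@H](O[Si](C)(C)C(C)(C)C)C(=O)C[C@](C)(O[Si](CC)(CC)CC)CC#C[Si](C)(C)C | intermediate
21 | methyl (2S,3R,6R)-9-bromo-3-[(tert-butyldimethylsilyl)oxy]-2-[(3R)-5,5-dimethoxy-3-(prop-1-en-2-yl)pentyl]-6-methyl-4-oxo-6-[(triethylsilyl)oxy]non-8-ynoate | C=C(C)[C@@H](CC(OC)OC)CC[C@H](C(=O)OC)[C@@H](O[Si](C)(C)C(C)(C)C)C(=O)C[C@](C)(O[Si](CC)(CC)CC)CC#CBr | intermediate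
22 | methyl (2S,3R,6R)-9-bromo-3-[(tert-butyldimethylsilyl)oxy]-6-methyl-4-oxo-2-[(3R)-5-oxo-3-(prop-1-en-2-yl)pentyl]-6-[(triethylsilyl)oxy]non-8-ynoate | C=C(C)[C@@H](CC=O)CC[C@H](C(=O)OC)[C@@H](O[Si](C)(C)C(C)(C)C)C(=O)C[C@](C)(O[Si](CC)(CC)CC)CC#CBr | intermediate
23 | methyl (2S,3R,6R)-9-bromo-3-[(tert-butyldimethylsilyl)oxy]-2-[(3R)-7-methoxy-5,7-dioxo-3-(prop-1-en-2-yl)heptyl]-6-methyl-4-oxo-6-[(triethylsilyl)oxy]non-8-ynoate | C=C(C)[C@@H](CC(=O)CC(=O)OC)CC[C@H](C(=O)OC)[C@@H](O[Si](C)(C)C(C)(C)C)C(=O)C[C@](C)(O[Si](CC)(CC)CC)CC#CBr | intermediate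
24 | methyl (2S,3R,6S)-9-bromo-3-[(tert-butyldimethylsilyl)oxy]-2-[(3R)-7-methoxy-5,7-dioxo-3-(prop-1-en-2-yl)heptyl]-6-methyl-4,8-dioxo-6-[(triethylsilyl)oxy]nonanoate | C=C(C)[C@@H](CC(=O)CC(=O)OC)CC[C@H](C(=O)OC)[C@@H](O[Si](C)(C)C(C)(C)C)C(=O)C[C@](C)(O[Si](CC)(CC)CC)CC(=O)CBr | intermediate
25 | dimethyl (4R,7S,8R,11R)-8-[(tert-butyldimethylsilyl)oxy]-11-methyl-2,9,13-trioxo-4-(prop-1-en-2-yl)-11-[(triethylsilyl)oxy]cyclotetradecane-1,7-dicarboxylate, both epimers at C1 of this name | C=C(C)[C@@H]1CC[C@H](C(=O)OC)[C@@H](O[Si](C)(C)C(C)(C)C)C(=O)C[C@](C)(O[Si](CC)(CC)CC)CC(=O)CC(C(=O)OC)C(=O)C1 | intermediate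
26 | dimethyl (3R,6R,7S,10R)-6-[(tert-butyldimethylsilyl)oxy]-3-methyl-5-oxo-10-(prop-1-en-2-yl)-3-[(triethylsilyl)oxy]-15-oxabicyclo[10.2.1]pentadeca-1(14),12-diene-7,13-dicarboxylate | C=C(C)[C@@H]1CC[C@H](C(=O)OC)[C@@H](O[Si](C)(C)C(C)(C)C)C(=O)C[C@](C)(O[Si](CC)(CC)CC)CC2=CC(C(=O)OC)=C(C1)O2 | intermediate
27 | dimethyl (3R,6R,7S,10R)-3,6-dihydroxy-3-methyl-5-oxo-10-(prop-1-en-2-yl)-15-oxabicyclo[10.2.1]pentadeca-1(14),12-diene-7,13-dicarboxylate (CNP0218204.1) | C=C(C)[C@@H]1CC[C@H](C(=O)OC)[C@@H](O)C(=O)C[C@](C)(O)CC2=CC(C(=O)OC)=C(C1)O2 | target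

**Step count and risks**

Total step count: 19. Longest linear sequence: 15 steps (steps 1–8, then 13–19); the branch from 13 (steps 9–12) joins at step 13.

Steps most likely to fail:

1. Step 18. The ring closure may lose to intermolecular alkylation (oligomers), to O-alkylation of the enolate, or to base-induced decomposition of the bromomethyl ketone before it is captured. Fallback: from 24, the β-keto ester would be silylated with N,O-bis(trimethylsilyl)acetamide to its (Z)-trimethylsilyl enol ether F1. Irradiation with blue light and Ir(ppy)3 (tris(2-phenylpyridinato)iridium) in MeCN at 1 mM would turn the C5–Br bond into an α-keto radical, which adds to C4 of the electron-rich enol ether. Oxidation of the resulting α-silyloxy radical with loss of the silyl group would give the macrocyclic triketone 25 without any base, and 25 would be cyclodehydrated with TsOH as in step 18 to reach 26.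

2. Step 13. Radical formation from the hindered, neopentyl-type iodide may be slow, so that the acyl–nickel intermediate is reduced or decarbonylated, or the iodide homo-couples. Fallback: from epoxide 16, opening with PhSO2Na would give (2R)-2-methyl-1-(phenylsulfonyl)-5-(trimethylsilyl)pent-4-yn-2-ol F2, which Et3SiOTf would convert into its triethylsilyl ether F3. Acid 12 would be converted into its N-methoxy-N-methylamide F4. The lithiated sulfone (n-BuLi, THF, −78 °C) would be acylated by F4 to the β-keto sulfone F5, and reductive desulfonylation with Bu3SnH and azobisisobutyronitrile would return to the route at 20.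

3. Step 6. The unactivated primary iodide may alkylate the dianion too slowly, so that the dianion decays by elimination and self-condensation, and the anti selectivity may erode at the temperature the alkylation needs. Fallback: from 7, magnesium in THF would give the Grignard reagent F6. CuI-catalysed opening of purchased dimethyl (2R,3R)-oxirane-2,3-dicarboxylate by F6, with inversion at the attacked carbon and retention at the carbinol carbon, would give 9 directly.

Further compounds
F1 | step 18 | (Z)-trimethylsilyl enol ether of the β-keto ester of 24 | C=C(C)[C@@H](C/C(O[Si](C)(C)C)=C/C(=O)OC)CC[C@H](C(=O)OC)[C@@H](O[Si](C)(C)C(C)(C)C)C(=O)C[C@](C)(O[Si](CC)(CC)CC)CC(=O)CBr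
F2 | step 13 | (2R)-2-methyl-1-(phenylsulfonyl)-5-(trimethylsilyl)pent-4-yn-2-ol | O=S(=O)(c1ccccc1)C[C@](C)(O)CC#C[Si](C)(C)C
F3 | step 13 | triethylsilyl ether of F2 | O=S(=O)(c1ccccc1)C[C@](C)(O[Si](CC)(CC)CC)CC#C[Si](C)(C)C
F4 | step 13 | N-methoxy-N-methylamide of acid 12 | C=C(C)[C@@H](CC(OC)OC)CC[C@H](C(=O)OC)[C@@H](O[Si](C)(C)C(C)(C)C)C(=O)N(C)OC
F5 | step 13 | 5-phenylsulfonyl derivative of 20 (β-keto sulfone, both epimers at the sulfonyl carbon) | C=C(C)[C@@H](CC(OC)OC)CC[C@H](C(=O)OC)[C@@H](O[Si](C)(C)C(C)(C)C)C(=O)C(S(=O)(=O)c1ccccc1)[C@](C)(O[Si](CC)(CC)CC)CC#C[Si](C)(C)C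
F6 | step 6 | [(3S)-5,5-dimethoxy-3-(prop-1-en-2-yl)pentyl]magnesium iodide | C=C(C)[C@@H](CC(OC)OC)CC[Mg]I
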